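**Retrosynthetic overview**

- The last two bonds made are O–CH3 at C5 and C5–allyl. The target goes back to the tertiary quinol and then to the 5,6-ortho-quinone of the dihydrobenzofuran, in which C5=O is ketone-like and C6=O is a vinylogous ester.
- The ortho-quinone comes from the 6-methoxy-5-phenol by oxidative loss of the methyl ether.
- The strategy rests on the five-membered ring O1–C2–C3–C3a–C7a, with aryl on C2 and methyl on C3 trans, fused to a six-membered ring that carries oxygen on C5 and C6. Cutting C3–C3a and O1–C2 maps it onto one C=O/α-CH edge of 2-methoxy-1,4-benzoquinone and the C=C of (E)-isoelemicin.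
- Ring order: both six-membered rings are bought, and the quinone ring becomes the carbocycle. The dihydrofuran is the only ring made, in a chiral titanium TADDOLate annulation that sets C2 and C3. C5 is set afterwards by catalyst-controlled allylboration.

Key step: step 3

Assumption: the (4R,5R)-TADDOLate of titanium is taken to give the (2S,3S) series, and the (S)-biphenol catalyst to deliver allyl to the Si face of C5=O. If either induction runs the other way, the antipodal ligand is used and nothing else changes.

**Route**

Step 1
Reactants: 1 2-methoxyhydroquinone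
Product: 2 2-methoxy-1,4-benzoquinone
Conditions: NaIO4 (1.1 equiv) on SiO2, CH2Cl2, rt
Reagents that add atoms: none
Why: Periodate oxidation of an electron-rich hydroquinone to the para-quinone is a clean two-electron oxidation, and no stereocentre is involved.

Step 2
Reactants: 3 5-bromo-1,2,3-trimethoxybenzene; 4 (E)-prop-1-enylboronic acid pinacol ester
Product: 5 (E)-isoelemicin
Conditions: Pd(dppf)Cl2 (3 mol %), K2CO3 (3 equiv), dioxane/H2O 4:1, 85 °C
Reagents that add atoms: none
Why: Suzuki–Miyaura coupling of an aryl bromide with an (E)-alkenylboronate goes with retention of alkene geometry, so it should give only the (E)-propenylarene that the trans annulation needs.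

Step 3
Reactants: 2 2-methoxy-1,4-benzoquinone; 5 (E)-isoelemicin
Product: 6 (2S,3S)-6-methoxy-3-methyl-2-(3,4,5-trimethoxyphenyl)-2,3-dihydro-1-benzofuran-5-ol
Conditions: TiCl4/Ti(OiPr)4 (1:1, 2 equiv Ti), (4R,5R)-TADDOL (2 equiv), CH2Cl2, rt; then 2, then 5 (1.5 equiv), −78 → −20 °C; H2O; recrystallisation
Reagents that add atoms: none
Why: The titanium(IV) TADDOLate binds quinone 2 through the C1 carbonyl and the neighbouring methoxy oxygen, which makes C5 the electrophilic site; the methyl-bearing alkene carbon of 5 bonds there (C3–C3a) and leaves a benzylic cation stabilised by the trimethoxyphenyl ring opposite a titanium enolate. The C4 carbonyl oxygen then captures the cation (O1–C2) in a 5-exo-trig closure onto the quinone-methide-like cation, and loss of the C3a proton aromatises the six-membered ring to the phenol. The closest known reaction type is the Lewis-acid-promoted formal [3+2] cycloaddition of 2-alkoxy-1,4-benzoquinones with (E)-propenylbenzenes, including its chiral titanium TADDOLate variant. C3 is set in the C–C bond-forming event, where the C2-symmetric diolate shields one face of the chelated quinone and so selects the alkene face that bonds; C2 is set in the ring closure, which is reversible at the benzylic cation and should settle on the trans arrangement of aryl and methyl that the (E)-alkene already favours. The step needs attack at C5 and closure through oxygen instead of carbon ([2+2] or [5+2]); two-point chelation at the methoxy-flanked carbonyl secures the first, and the electron-rich aryl group together with warming above −78 °C, which lets any kinetic cyclobutane reopen to the zwitterion, secures the second.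

Step 4
Reactants: 6 (2S,3S)-6-methoxy-3-methyl-2-(3,4,5-trimethoxyphenyl)-2,3-dihydro-1-benzofuran-5-ol
Product: 7 (2S,3S)-3-methyl-2-(3,4,5-trimethoxyphenyl)-2,3-dihydro-1-benzofuran-5,6-dione
Conditions: IBX (1.2 equiv), DMF, 0 °C → rt, dark; cold neutral aqueous work-up; used at once
Reagents that add atoms: 2-iodoxybenzoic acid (IBX), O=C1OI(=O)(O)c2ccccc12
Why: In the IBX oxidative demethylation of a 2-methoxyphenol the aryloxy-iodane delivers oxygen intramolecularly to the methoxy-bearing ortho carbon and methanol is lost, so the ortho-quinone should form without cleavage of the para C7a–O1 bond and, under neutral conditions, without enolisation toward C3.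

Step 5
Reactants: 8 allylmagnesium bromide; 9 triisopropyl borate
Product: 11 allyldiisopropoxyborane, via bromomagnesium allyltriisopropoxyborate 10 (not isolated)
Conditions: Et2O, −78 °C → rt; then HCl (1.0 equiv, in Et2O), 0 °C; filtration under Ar; distillation
Reagents that add atoms: none
Why: Addition of a Grignard reagent to a trialkyl borate gives the ate complex, and protonolysis with anhydrous HCl removes one isopropoxide as isopropanol to leave the boronic ester (boronate synthesis from organomagnesium and borate).

Step 6
Reactants: 7 (2S,3S)-3-methyl-2-(3,4,5-trimethoxyphenyl)-2,3-dihydro-1-benzofuran-5,6-dione; 11 allyldiisopropoxyborane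
Product: 13 (2S,3S,5R)-5-allyl-5-hydroxy-3-methyl-2-(3,4,5-trimethoxyphenyl)-2,3-dihydro-1-benzofuran-6(5H)-one, via C5-O-diisopropoxyboryl quinol 12 (not isolated)
Conditions: 11 (1.5 equiv), (S)-3,3'-dibromo-1,1'-bi-2-naphthol (15 mol %), PhCF3/toluene 3:1, −35 °C; pH 7 buffer
Reagents that add atoms: none
Why: Proposed new method: chiral-biphenol-catalysed asymmetric allylboration is known for ketones (aryl, alkyl and α,β-unsaturated) but not for an ortho-quinone carbonyl; exchange of one isopropoxy group of 11 for the binaphthol gives a more Lewis-acidic chiral allylboronate that binds the carbonyl oxygen and transfers allyl through a closed six-membered chair transition state, so only 1,2-addition is possible; C5=O is the ketone-like carbonyl whereas C6=O is a vinylogous ester (O1–C7a=C7–C6=O), so addition should take place at C5; the catalyst is to place allyl on the Si face of C5=O, which is also the face remote from the C3 methyl group, giving the 5R quaternary carbinol; the medium is free of base, so the C3–H of the quinone is not enolised.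

Step 7
Reactants: 13 (2S,3S,5R)-5-allyl-5-hydroxy-3-methyl-2-(3,4,5-trimethoxyphenyl)-2,3-dihydro-1-benzofuran-6(5H)-one
Product: 14 (2S,3S,5R)-5-allyl-5-methoxy-3-methyl-2-(3,4,5-trimethoxyphenyl)-2,3-dihydro-1-benzofuran-6(5H)-one
Conditions: MeI (10 equiv), Ag2O (3 equiv), 4 Å MS, MeCN, rt → 35 °C, dark
Reagents that add atoms: iodomethane, CI
Why: Purdie methylation (Ag2O/MeI) alkylates the tertiary α-ketol hydroxyl without generating a free alkoxide, which should avoid anionic oxy-Cope and α-ketol shifts of the allyl group, and C5 is not touched, so its configuration is kept.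

**Compound list**

1 | 2-methoxyhydroquinone | COc1cc(O)ccc1O | starting material
2 | 2-methoxy-1,4-benzoquinone | COC1=CC(=O)C=CC1=O | intermediate
3 | 5-bromo-1,2,3-trimethoxybenzene | COc1cc(Br)cc(OC)c1OC | starting material
4 | (E)-prop-1-enylboronic acid pinacol ester | C/C=C/B1OC(C)(C)C(C)(C)O1 | starting material
5 | (E)-isoelemicin, 1,2,3-trimethoxy-5-[(E)-prop-1-enyl]benzene | C/C=C/c1cc(OC)c(OC)c(OC)c1 | intermediate
6 | (2S,3S)-6-methoxy-3-methyl-2-(3,4,5-trimethoxyphenyl)-2,3-dihydro-1-benzofuran-5-ol (trans) | Oc1cc2c(cc1OC)O[C@H](c1cc(OC)c(OC)c(OC)c1)[C@H]2C | intermediate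
7 | (2S,3S)-3-methyl-2-(3,4,5-trimethoxyphenyl)-2,3-dihydro-1-benzofuran-5,6-dione | O=C1C=C2C(=CC1=O)O[C@H](c1cc(OC)c(OC)c(OC)c1)[C@H]2C | intermediate
8 | allylmagnesium bromide | C=CC[Mg]Br | starting material
9 | triisopropyl borate | CC(C)OB(OC(C)C)OC(C)C | starting material
10 | bromomagnesium allyltriisopropoxyborate | C=CC[B-](OC(C)C)(OC(C)C)OC(C)C.[Mg+]Br | intermediate
11 | allyldiisopropoxyborane | C=CCB(OC(C)C)OC(C)C | intermediate
12 | (2S,3S,5R)-5-allyl-5-[(diisopropoxyboryl)oxy]-3-methyl-2-(3,4,5-trimethoxyphenyl)-2,3-dihydro-1-benzofuran-6(5H)-one | C=CC[C@@]1(OB(OC(C)C)OC(C)C)C=C2C(=CC1=O)O[C@H](c1cc(OC)c(OC)c(OC)c1)[C@H]2C | intermediate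
13 | (2S,3S,5R)-5-allyl-5-hydroxy-3-methyl-2-(3,4,5-trimethoxyphenyl)-2,3-dihydro-1-benzofuran-6(5H)-one | C=CC[C@@]1(O)C=C2C(=CC1=O)O[C@H](c1cc(OC)c(OC)c(OC)c1)[C@H]2C | intermediate
14 | (2S,3S,5R)-5-allyl-5-methoxy-3-methyl-2-(3,4,5-trimethoxyphenyl)-2,3-dihydro-1-benzofuran-6(5H)-one (CNP0316836.2) | C=CC[C@@]1(OC)C=C2C(=CC1=O)O[C@H](c1cc(OC)c(OC)c(OC)c1)[C@H]2C | target

**Step count**

Total: 7 steps. Longest linear sequence: 5 steps (step 1 or 2, then 3, 4, 6, 7).

**Steps most likely to fail**

Step 6 (proposed new method). The catalysed pathway may not outrun the uncatalysed addition of the boronate to the activated quinone carbonyl, so facial discrimination at C5 could be poor, and some attack at the C6 carbonyl is conceivable. The fallback sets out from 7 and uses chemistry known for 1,2-diones and ortho-quinones: Barbier allylation with allyl bromide and indium powder in THF/H2O at room temperature. It relies on the substrate alone and should give 13 together with its C5 epimer (2S,3S,5S)-5-allyl-5-hydroxy-3-methyl-2-(3,4,5-trimethoxyphenyl)-2,3-dihydro-1-benzofuran-6(5H)-one F1. The two tertiary alcohols are separated by chromatography, and the route is rejoined at 13.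

Step 3. The zwitterion may be diverted into carbon–carbon closure ([2+2] or [5+2] adducts), and enantiofacial control by the diolate may be incomplete. The fallback sets out from 2 and 5 and runs the annulation with the achiral TiCl4/Ti(OiPr)4 promoter in CH2Cl2 from −78 °C to room temperature, conditions under which the dihydrobenzofuran is the thermodynamic outcome. This should give trans 6 as the racemate with its enantiomer (2R,3R)-6-methoxy-3-methyl-2-(3,4,5-trimethoxyphenyl)-2,3-dihydro-1-benzofuran-5-ol F2. The enantiomers are separated by preparative chromatography on a chiral stationary phase, and the route is rejoined at 6.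

Step 4. Oxygen may be delivered to the unsubstituted ortho carbon C4 and not to C6, and the ortho-quinone may tautomerise through C3–H toward a quinone methide, with loss of the C3 configuration. The fallback sets out from 5 and avoids the demethylation. Commercial 2-(benzyloxy)phenol is oxidised with Fremy's salt to 2-(benzyloxy)-1,4-benzoquinone F3. This quinone is used in the same titanium TADDOLate annulation with 5 to give (2S,3S)-6-(benzyloxy)-3-methyl-2-(3,4,5-trimethoxyphenyl)-2,3-dihydro-1-benzofuran-5-ol F4. Hydrogenolysis (H2, Pd/C, EtOAc, rt) should give (2S,3S)-3-methyl-2-(3,4,5-trimethoxyphenyl)-2,3-dihydro-1-benzofuran-5,6-diol F5. Oxidation of this catechol with Ag2O in Et2O at 0 °C gives 7, which is carried straight into step 6.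

**Further compounds**

F1 | step 6 | (2S,3S,5S)-5-allyl-5-hydroxy-3-methyl-2-(3,4,5-trimethoxyphenyl)-2,3-dihydro-1-benzofuran-6(5H)-one | C=CC[C@]1(O)C=C2C(=CC1=O)O[C@H](c1cc(OC)c(OC)c(OC)c1)[C@H]2C
F2 | step 3 | (2R,3R)-6-methoxy-3-methyl-2-(3,4,5-trimethoxyphenyl)-2,3-dihydro-1-benzofuran-5-ol | Oc1cc2c(cc1OC)O[C@@H](c1cc(OC)c(OC)c(OC)c1)[C@@H]2C
F3 | step 4 | 2-(benzyloxy)-1,4-benzoquinone | O=C1C=CC(=O)C(OCc2ccccc2)=C1
F4 | step 4 | (2S,3S)-6-(benzyloxy)-3-methyl-2-(3,4,5-trimethoxyphenyl)-2,3-dihydro-1-benzofuran-5-ol | Oc1cc2c(cc1OCc1ccccc1)O[C@H](c1cc(OC)c(OC)c(OC)c1)[C@H]2C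
F5 | step 4 | (2S,3S)-3-methyl-2-(3,4,5-trimethoxyphenyl)-2,3-dihydro-1-benzofuran-5,6-diol | Oc1cc2c(cc1O)O[C@H](c1cc(OC)c(OC)c(OC)c1)[C@H]2C
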